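3 readings of target are asked of one flask, and 2 earlier runs stand beside it.

| setting | west | north-east | flask |
|---|---|---|---|
| substrate | 0.30 M | 0.30 M | 0.30 M |
| reagent | 0.38 M | 0.59 M | 0.270 M |
| free catalyst | 3 mM | 3 mM | 3.0 mM |
| remark | run made earlier | run made earlier |  |
| time |  |  | 2.5 h |

| run | time / h | target / % | substrate / % |
|---|---|---|---|
| west | 0.250 | 3.9 | 56.8 |
| west | 0.333 | 5.5 | 48.4 |
| west | 0.500 | 13.4 | 34.9 |
| west | 0.833 | 26.2 | 19.9 |
| west | 1.33 | 42.6 | 7.3 |
| west | 2.00 | 59.4 | 3.8 |
| west | 3.00 | 76.4 | 0.2 |
| north-east | 0.417 | 12.8 | 40.6 |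
| north-east | 0.833 | 34.0 | 17.1 |
| north-east | 1.33 | 54.4 | 6.0 |
| north-east | 1.50 | 60.9 | 3.3 |
| north-east | 2.00 | 74.8 | 3.3 |
| north-east | 2.50 | 82.9 | 0 |
| north-east | 3.00 | 89.3 | 0 |

(each reading ± 1 percentage point)

- amount of target in percent of the substrate charged, at 30 min, 80 min and 2.5 h

- the numbers in the tables scatter by 1 percentage point (one standard deviation)
- steps under discussion: reagent + catalyst intermediate -> free catalyst + target; substrate + free catalyst -> free catalyst + open intermediate; free catalyst + open intermediate <-> catalyst intermediate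

At 0.833 h the substrate readings of the two runs give a mean first-order constant 2.03 h⁻¹, which I call s. The catalyst charge is 1.00 % of the substrate charge, so I count the part of the charge that is neither substrate nor target as open intermediate, I.

The quantity to carry is the handover coefficient g: target made per hour, divided by I and by the molar reagent, both taken at mid-stretch. Between 0.833 h and 1.33 h the west run gives 2.29 M⁻¹ h⁻¹ and the north-east run 2.03 M⁻¹ h⁻¹, so g is 2.16 M⁻¹ h⁻¹.

Ben holds the reagent at its charge, a pseudo-first-order handover with κ = g times reagent, here 0.583 h⁻¹. The exact chain substrate to I to target, with constants s and κ, then gives him 9.79 % at 30 min and 67.6 % at 2.5 h.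

Ana objects that each target takes one reagent. She puts his 67.6 % back, using the mean reagent of the run, and gets 51.1 %. Going round once more gives 55.8 %. The same rounds at 80 min go from 38.2 % through 31.9 % to 33.0 %. At 30 min Ben's figure uses 10.9 % of the reagent charge, and she lets it stand. I commit to her numbers.

The forecast, which also has the “reagent runs down”, reaches its own 10.5 %, 36 % and 57 %.

The flask gives 11.0 %, 34.0 % and 55.2 %.

    reagent + catalyst intermediate → free catalyst + target (k = 0.107 M⁻¹ s⁻¹)
    substrate + free catalyst → free catalyst + open intermediate (k = 0.241 M⁻¹ s⁻¹)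
    free catalyst + open intermediate ⇌ catalyst intermediate (K = 4.83 M⁻¹, k = 0.213 M⁻¹ s⁻¹)

Ben's 67.6 % stands 12 percentage points above the flask at 2.5 h, but at 30 min his 9.79 % stands 1.2 points below it, and his view is nearest early in this flask, where 95.6 % of the reagent charge is present at 0.250 h. From 2.5 h to 5.00 h this flask's target climbs from 55.2 % to 74.8 %, while I falls from 43.2 % to 25.0 % and reagent from 0.104 M to 0.0456 M. Over that stretch g reads 3.06 M⁻¹ h⁻¹, higher than the carried 2.16 M⁻¹ h⁻¹.

(The numbers in the tables were computed for an exercise, and the scatter is random.)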